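## The problem

Target **21** is an unsymmetrical bis-coumarin. C3 of a 7-hydroxy-6,8-dimethoxycoumarin (rings A and B, unprimed locants) carries an ether oxygen that is O7' of a second 6',8'-dimethoxycoumarin (benzene ring C, pyranone ring D, primed locants). This oxygen lies between the C6' and C8' methoxy groups and is bonded to an sp2 carbon of an enol lactone, so joining two finished coumarins at C3–O7' would require a hindered, weakly nucleophilic phenoxide to attack an unactivated vinylic carbon. There is no stereocentre; the task is regiochemical, namely placing six oxygen substituents and two pyranone rings on two benzene rings. Both lactones open in hydroxide or alkoxide, the free C7 phenol between two methoxy groups is easily oxidised, and four aryl methyl ethers rule out strong Lewis acids, so a single phenol protecting group that leaves in dilute acid is wanted. Rings A and C show the same sequence on four adjacent carbons (lactone O, OMe, O, OMe), which invites one building block for both. Ring D can be closed selectively because O1' of ring C has only one free ortho carbon, C4a'; the other, C8', bears a methoxy group, so a chain delivered from O1' by a sigmatropic shift can rearomatise only where ring D must be fused.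

## Retrosynthesis

**21 ⇒ 20.** The O7–CH2OMe bond is cut last. A methoxymethyl (MOM) ether on O7 is the only protecting group in the late route; it tolerates organolithium, carbonate, carbodiimide, neutral heating and buffered chromium oxidation, and leaves in dilute acid that touches neither lactone nor the methyl ethers.

**20 ⇒ 19.** The C2' carbonyl of ring D is traced back to a CH2 group, giving 2H-chromene **19**. Closing ring D directly at the lactone level from an aryl propiolate would need strong acid or a noble metal on a substrate carrying an acid-labile MOM group. The CH2 level is what a reagent-free rearrangement delivers, and C2' is then the only methylene that is both allylic and attached to oxygen, so the oxidant has a single obvious site.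

**19 ⇒ 15.** Cutting C4'–C4a' and moving the three-carbon unit back to O1' gives aryl propargyl ether **15**. The forward reaction is a propargyl Claisen shift followed by a hydrogen shift and an oxa-electrocyclization. It needs no reagent, so the finished unprimed coumarin, the MOM ether and the hindered C3–O7' ether are only spectators. Placing it after the last basic step means ring D never meets hydroxide. Regiochemistry is fixed by the C8' methoxy group.

**15 ⇒ 7 + 13.** The C3=C4 double bond and the O1–C2 lactone bond of ring B are cut together (Perkin-type condensation), giving salicylaldehyde **7** and aryloxyacetic acid **13**. The difficult C3–O7' bond is thereby already present in **13** as an ordinary alkyl aryl ether. The neighbouring cut, coupling a 3-halocoumarin with the hindered phenol, would attempt exactly the substitution at sp2 carbon that the structure disfavours. The condensation also delivers ring B at the coumarin oxidation level, with no later dehydrogenation.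

**13 ⇒ 12 ⇒ 10 + 11.** The O7'–CH2 bond is formed by Williamson alkylation of phenol **10** with methyl bromoacetate **11** (substitution at a primary carbon, insensitive to the two flanking methoxy groups). Saponification of ester **12** then gives **13** before any lactone exists.

**10 ⇒ 9 ⇒ 5 + 8.** The O1'–CH2 bond comes from phenol **5** and propargyl bromide **8**. In **5** the future O1' is a free hydroxyl and the future O7' is masked as a MOM ether, so the two oxygens are alkylated one after the other with no selectivity question; acid removal of MOM from **9** gives **10**.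

**7 ⇒ 5.** The C4–C4a bond (formyl carbon to ring A) is made by magnesium-mediated ortho-formylation of the same phenol **5**. Only one ortho position is free, and it is the one required. Electrophilic formylation under Lewis acid would threaten the MOM group and is governed by the methoxy groups instead of the hydroxyl.

**5 ⇒ 2 ⇒ 1.** The C–O bond that becomes O1 and O1' is introduced by directed ortho-metalation, borylation and oxidation of MOM ether **2**, made from commercial 2,6-dimethoxyphenol **1**. Compound **2** is symmetrical, so both positions ortho to a methoxy group are equivalent. A formylation–oxidation sequence to the same phenol would cost two or three more steps.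

## Roads not taken

**Alternative 1:** ring A and ring B are made together by cutting C5–C6, C8–C8a and O1–C2. Under a strong alkoxide base, 1,3-dimethoxyacetone **A2** would add through one α-carbon to the methoxymethylidene carbon of glutarate **A3** and through the other to the adjacent ester. After loss of methanol and aromatisation the new C8a phenol lactonises to the racemic 3,4-dihydrocoumarin **A1**.
- Merits: two rings in one operation, the 6-OMe/7-OH/8-OMe array comes from a symmetrical three-carbon ketone, and the C7 hydroxyl appears unprotected. In bond-forming density this is better than the chosen plan.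
- Weak points: **A3** already contains the finished primed lactone, which must survive alkoxide. Its C3 protons are vinylogously acidic, and the derived anion can expel the aryloxide at C2. Making **A3** requires a hindered phenoxide to displace a secondary halide. **A1** must still be dehydrogenated at C3–C4 in the presence of a free, electron-rich phenol.
- Comparison: the chosen plan is less dense but exposes no lactone to strong base, forms the hindered ether at a primary carbon, and obtains the C3=C4 bond from the condensation itself.

**Alternative 2:** C2–C3 and C3–O7' are cut. Arylacetaldehyde **A6**, chloroform **A7** and isofraxidin **A5** would combine under an amidine base and then hydroxide through the usual Jocic sequence (addition of the trichloromethyl anion, epoxide formation, opening by the phenoxide, hydrolysis) to give racemic α-aryloxy acid **A4**.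
- Merits: the most convergent route. The whole primed coumarin is bought as **A5**, so the primed half costs no steps, against seven steps (4 to 10) spent here on ring C and ring D. The hindered C–O bond is made at a very reactive electrophile.
- Weak points: hydroxide opens the lactone of **A5**, and reclosure is lost if the cinnamate isomerises. The coumarin 7-phenoxide is hindered and weakly nucleophilic, so hydroxide competes for the epoxide. **A6** is enolisable and needs its own synthesis of about five steps. The key step closes no ring, so MOM removal, lactonisation and a late dehydrogenation of a racemic dihydrocoumarin remain.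
- Comparison: the chosen plan sets against the longer primed half a sequence in which every ring closure is regiochemically forced and ring B arrives at the correct oxidation level.

**Alternative 3:** ring A is built by cutting C8a–C4a and C5–C6. The 2-silyloxyfuran **A9** would add to methyl propiolate **A10** across its C2 and C5; opening of the oxygen bridge aromatises to benzoate **A8**.
- Merits: complete regiocontrol, and four ring-A oxygens that arrive differently substituted (silyl, methyl, benzyl, free hydroxyl). This orthogonality is better than the chosen plan, which relies on a single MOM group and on the symmetry of **1**.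
- Weak points: it constructs a benzene ring whose oxygenation pattern can be bought. **A8** still needs O-methylation, ester-to-aldehyde adjustment and desilylation before the same kind of condensation used here. The benzyl group must finally be removed by hydrogenolysis beside two coumarin double bonds, or by a Lewis acid that endangers methyl ethers. It does not address ring D or the ether link.
- Comparison: the chosen plan reaches salicylaldehyde **7** in three steps from **1** and uses a protecting group that leaves in dilute acid.

Key step: step 9

Remark: the target has no stereocentre, so no configuration has to be assigned.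

## Route

Step 1
Reactants: 1 2,6-dimethoxyphenol
Product: 2 1,3-dimethoxy-2-(methoxymethoxy)benzene
Conditions: NaH, MOMCl, DMF, 0 °C to rt
Reagents that add atoms: chloromethyl methyl ether, COCCl
Why: Williamson-type O-alkylation of the sodium phenoxide with a very reactive α-chloro ether, which is standard for hindered 2,6-disubstituted phenols.

Step 2
Reactants: 2 1,3-dimethoxy-2-(methoxymethoxy)benzene
Product: 5 2,4-dimethoxy-3-(methoxymethoxy)phenol, via aryllithium 3 (not isolated), via dimethyl arylboronate 4 (not isolated)
Conditions: n-BuLi, TMEDA, THF, 0 °C; B(OMe)3, −78 °C to rt; AcOH, 30% aq H2O2, 0 °C to rt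
Reagents that add atoms: hydrogen peroxide, OO
Why: Directed ortho-metalation beside a methoxy group (the two candidate positions are equivalent by symmetry), borylation and oxidative aryl migration from boron to oxygen; this hydroxylation sequence is established for 1,2,3-trialkoxybenzenes and the MOM acetal tolerates it.

Step 3
Reactants: 5 2,4-dimethoxy-3-(methoxymethoxy)phenol
Product: 7 2-hydroxy-3,5-dimethoxy-4-(methoxymethoxy)benzaldehyde, via salicyl alcohol 6 (not isolated)
Conditions: MgCl2, Et3N, (CH2O)n, MeCN, reflux
Reagents that add atoms: formaldehyde (from paraformaldehyde), C=O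
Why: Casnati–Skattebøl ortho-formylation: the magnesium phenoxide delivers formaldehyde to the only free ortho carbon and the resulting salicyl alcohol 6 is oxidised in the flask by hydride transfer to a second formaldehyde; the basic medium spares the MOM group.

Step 4
Reactants: 5 2,4-dimethoxy-3-(methoxymethoxy)phenol; 8 propargyl bromide
Product: 9 1,3-dimethoxy-2-(methoxymethoxy)-4-(prop-2-yn-1-yloxy)benzene
Conditions: K2CO3, acetone, reflux
Reagents that add atoms: none
Why: Williamson ether synthesis at a primary propargylic carbon; carbonate is too weak to isomerise the propargyl ether to an allenyl ether.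

Step 5
Reactants: 9 1,3-dimethoxy-2-(methoxymethoxy)-4-(prop-2-yn-1-yloxy)benzene
Product: 10 2,6-dimethoxy-3-(prop-2-yn-1-yloxy)phenol
Conditions: conc. HCl (cat.), MeOH, 50 °C
Reagents that add atoms: none
Why: Acid-catalysed acetal exchange with methanol removes the MOM group as dimethoxymethane; aryl methyl and aryl propargyl ethers are inert to dilute acid.

Step 6
Reactants: 10 2,6-dimethoxy-3-(prop-2-yn-1-yloxy)phenol; 11 methyl bromoacetate
Product: 12 methyl 2-[2,6-dimethoxy-3-(prop-2-yn-1-yloxy)phenoxy]acetate
Conditions: K2CO3, DMF, rt to 50 °C
Reagents that add atoms: none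
Why: Williamson alkylation of the doubly ortho-substituted phenoxide with an activated primary bromide; this forms the future C3–O7' linkage by substitution at sp3 carbon, where steric hindrance matters little.

Step 7
Reactants: 12 methyl 2-[2,6-dimethoxy-3-(prop-2-yn-1-yloxy)phenoxy]acetate
Product: 13 2-[2,6-dimethoxy-3-(prop-2-yn-1-yloxy)phenoxy]acetic acid
Conditions: LiOH·H2O, THF–H2O, rt; then 1 M HCl
Reagents that add atoms: lithium hydroxide, [Li+].[OH-]
Why: Ester saponification by acyl–oxygen cleavage; no lactone is present yet and the propargyl ether is stable to aqueous hydroxide at room temperature.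

Step 8
Reactants: 7 2-hydroxy-3,5-dimethoxy-4-(methoxymethoxy)benzaldehyde; 13 2-[2,6-dimethoxy-3-(prop-2-yn-1-yloxy)phenoxy]acetic acid
Product: 15 3-[2,6-dimethoxy-3-(prop-2-yn-1-yloxy)phenoxy]-6,8-dimethoxy-7-(methoxymethoxy)-2H-chromen-2-one, via aryl ester 14 (not isolated)
Conditions: DCC, DMSO, 110 °C
Reagents that add atoms: none
Why: Perkin–Oglialoro-type coumarin synthesis under carbodiimide activation, known for aryloxyacetic acids: the phenol of 7 is acylated to ester 14, whose α-aryloxy methylene condenses intramolecularly with the ortho aldehyde and dehydrates to the C3=C4 bond. Both ortho positions of the phenol of 7 are occupied, so the methylthiomethylation that DCC–DMSO can cause on phenols has no site, and 110 °C is well below the onset of the propargyl Claisen shift.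

Step 9
Reactants: 15 3-[2,6-dimethoxy-3-(prop-2-yn-1-yloxy)phenoxy]-6,8-dimethoxy-7-(methoxymethoxy)-2H-chromen-2-one
Product: 19 3-[(6,8-dimethoxy-2H-chromen-7-yl)oxy]-6,8-dimethoxy-7-(methoxymethoxy)-2H-chromen-2-one, via allenyl dienone 16 (not isolated), via ortho-allenylphenol 17 (not isolated), via ortho-quinone methide 18 (not isolated)
Conditions: PhNEt2 (degassed), 200–210 °C, Ar
Reagents that add atoms: none
Why: A (3,3) sigmatropic shift carries the propargyl group from O1' to C4a' with allylic transposition, forming C4'–C4a' and giving allenyl dienone 16, which enolises to ortho-allenylphenol 17. A 1,5-hydrogen shift from the phenolic oxygen to the central allene carbon gives the (Z)-configured ortho-quinone methide 18, and a thermally allowed disrotatory six-electron oxa-electrocyclization re-forms O1'–C2' and closes ring D. The closest known reaction is the thermal rearrangement of aryl propargyl ethers to 2H-chromenes in N,N-diethylaniline, including 2-methoxyphenyl propargyl ethers, which give 8-methoxy-2H-chromenes. Ring D thus closes by electrocyclization of a 1-oxatriene, not by ionic attack, so no acid, base or metal is needed. No stereocentre is created; the sp3 centre of 16 is transient and disappears on enolisation. The step needs ortho regioselectivity and chromene-over-benzofuran selectivity. The first is secured by the C8' methoxy group, since a shift to C8' gives a dienone that cannot enolise and reverts. The second is secured by the neutral amine solvent without fluoride or alkoxide, so no phenoxide is present to add to the allene in the five-membered mode. The unprimed coumarin, the MOM acetal and the C3–O7' vinyl aryl ether have no thermal pathway at this temperature.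

Step 10
Reactants: 19 3-[(6,8-dimethoxy-2H-chromen-7-yl)oxy]-6,8-dimethoxy-7-(methoxymethoxy)-2H-chromen-2-one
Product: 20 3-[(6,8-dimethoxy-2-oxo-2H-chromen-7-yl)oxy]-6,8-dimethoxy-7-(methoxymethoxy)-2H-chromen-2-one
Conditions: C5H5NH[CrO3Cl] (pyridinium chlorochromate), NaOAc, Celite, CH2Cl2, reflux
Reagents that add atoms: pyridinium chlorochromate, [O-][Cr](=O)(=O)Cl.c1cc[nH+]cc1
Why: Oxidation of 2H-chromenes to coumarins by hexavalent chromium is a known allylic oxidation; C2' is the only methylene that is both allylic and oxygen-bound, and the electron-rich ring C stabilises positive charge developing there. Sodium acetate buffers the medium for the MOM ether, and the phenol that would be oxidised is still protected.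

Step 11
Reactants: 20 3-[(6,8-dimethoxy-2-oxo-2H-chromen-7-yl)oxy]-6,8-dimethoxy-7-(methoxymethoxy)-2H-chromen-2-one
Product: 21 7-hydroxy-6,8-dimethoxy-3-[(6,8-dimethoxy-2-oxo-2H-chromen-7-yl)oxy]-2H-chromen-2-one
Conditions: 2 M HCl, MeOH–THF, 50 °C
Reagents that add atoms: none
Why: Acid-catalysed acetal exchange removes the MOM group as dimethoxymethane; coumarin lactones and aryl methyl ethers are stable to dilute acid, and no base is used, so neither lactone opens.

## Compound list

1 | 2,6-dimethoxyphenol | COc1cccc(OC)c1O | starting material
2 | 1,3-dimethoxy-2-(methoxymethoxy)benzene | COCOc1c(OC)cccc1OC | intermediate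
3 | [2,4-dimethoxy-3-(methoxymethoxy)phenyl]lithium | [Li]c1ccc(OC)c(OCOC)c1OC | intermediate (not isolated)
4 | dimethyl [2,4-dimethoxy-3-(methoxymethoxy)phenyl]boronate | COB(OC)c1ccc(OC)c(OCOC)c1OC | intermediate (not isolated)
5 | 2,4-dimethoxy-3-(methoxymethoxy)phenol | COCOc1c(OC)ccc(O)c1OC | intermediate
6 | 6-(hydroxymethyl)-2,4-dimethoxy-3-(methoxymethoxy)phenol (present as its magnesium salt) | COCOc1c(OC)cc(CO)c(O)c1OC | intermediate (not isolated)
7 | 2-hydroxy-3,5-dimethoxy-4-(methoxymethoxy)benzaldehyde | COCOc1c(OC)cc(C=O)c(O)c1OC | intermediate
8 | propargyl bromide (3-bromoprop-1-yne) | BrCC#C | starting material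
9 | 1,3-dimethoxy-2-(methoxymethoxy)-4-(prop-2-yn-1-yloxy)benzene | C#CCOc1ccc(OC)c(OCOC)c1OC | intermediate
10 | 2,6-dimethoxy-3-(prop-2-yn-1-yloxy)phenol | C#CCOc1ccc(OC)c(O)c1OC | intermediate
11 | methyl bromoacetate | COC(=O)CBr | starting material
12 | methyl 2-[2,6-dimethoxy-3-(prop-2-yn-1-yloxy)phenoxy]acetate | C#CCOc1ccc(OC)c(OCC(=O)OC)c1OC | intermediate
13 | 2-[2,6-dimethoxy-3-(prop-2-yn-1-yloxy)phenoxy]acetic acid | C#CCOc1ccc(OC)c(OCC(=O)O)c1OC | intermediate
14 | 6-formyl-2,4-dimethoxy-3-(methoxymethoxy)phenyl 2-[2,6-dimethoxy-3-(prop-2-yn-1-yloxy)phenoxy]acetate | C#CCOc1ccc(OC)c(OCC(=O)Oc2c(C=O)cc(OC)c(OCOC)c2OC)c1OC | intermediate (not isolated)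
15 | 3-[2,6-dimethoxy-3-(prop-2-yn-1-yloxy)phenoxy]-6,8-dimethoxy-7-(methoxymethoxy)-2H-chromen-2-one | C#CCOc1ccc(OC)c(Oc2cc3cc(OC)c(OCOC)c(OC)c3oc2=O)c1OC | intermediate
16 | 3-{[2,6-dimethoxy-3-oxo-4-(propa-1,2-dien-1-yl)cyclohexa-1,5-dien-1-yl]oxy}-6,8-dimethoxy-7-(methoxymethoxy)-2H-chromen-2-one (racemic, transient) | C=C=CC1C=C(OC)C(Oc2cc3cc(OC)c(OCOC)c(OC)c3oc2=O)=C(OC)C1=O | intermediate (not isolated)
17 | 3-[3-hydroxy-2,6-dimethoxy-4-(propa-1,2-dien-1-yl)phenoxy]-6,8-dimethoxy-7-(methoxymethoxy)-2H-chromen-2-one | C=C=Cc1cc(OC)c(Oc2cc3cc(OC)c(OCOC)c(OC)c3oc2=O)c(OC)c1O | intermediate (not isolated)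
18 | 3-{[(4Z)-2,6-dimethoxy-3-oxo-4-(prop-2-en-1-ylidene)cyclohexa-1,5-dien-1-yl]oxy}-6,8-dimethoxy-7-(methoxymethoxy)-2H-chromen-2-one | C=C/C=C1/C=C(OC)C(Oc2cc3cc(OC)c(OCOC)c(OC)c3oc2=O)=C(OC)C1=O | intermediate (not isolated)
19 | 3-[(6,8-dimethoxy-2H-chromen-7-yl)oxy]-6,8-dimethoxy-7-(methoxymethoxy)-2H-chromen-2-one | COCOc1c(OC)cc2cc(Oc3c(OC)cc4C=CCOc4c3OC)c(=O)oc2c1OC | intermediate
20 | 3-[(6,8-dimethoxy-2-oxo-2H-chromen-7-yl)oxy]-6,8-dimethoxy-7-(methoxymethoxy)-2H-chromen-2-one | COCOc1c(OC)cc2cc(Oc3c(OC)cc4ccc(=O)oc4c3OC)c(=O)oc2c1OC | intermediate
21 | 7-hydroxy-6,8-dimethoxy-3-[(6,8-dimethoxy-2-oxo-2H-chromen-7-yl)oxy]-2H-chromen-2-one | COc1cc2cc(Oc3c(OC)cc4ccc(=O)oc4c3OC)c(=O)oc2c(OC)c1O | target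

## Step count and risk

Total step count: 11. Longest linear sequence: 10 steps (steps 1, 2, 4, 5, 6, 7, 8, 9, 10, 11, from **1** to **21**); step 3 is a one-step branch from the shared phenol **5**.

**Step 9 (key step).** The most likely failures are thermal: oligomerisation of the terminal alkyne or of the electron-rich chromene at 200 °C, loss of the MOM group through adventitious acid, and diversion of the reversible shift to C8' into an irreversible intramolecular cycloaddition of the allene onto the dienone. Fallback: starting from **15**, the pericyclic cascade is replaced by π-acid catalysis. Ph3PAuNTf2 (monovalent gold) in CH2Cl2 at room temperature should activate the alkyne for intramolecular hydroarylation by C4a' in the six-membered endo mode, forming the same C4'–C4a' bond without breaking O1'–C2'. It returns to the route at **19** and makes no new compound (entry F0).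

**Step 8.** The hindered, hydrogen-bonded phenol of **7** may be acylated slowly, so the activated acid can rearrange to an unreactive N-acylurea. The weakly acidic α-aryloxy methylene of ester **14** may also fail to condense, leaving the sequence stalled at the ester. Fallback: starting from phenol **10**, insertion of the carbene from methyl 2-diazo-2-(dimethoxyphosphoryl)acetate into the O–H bond, catalysed by Rh2(OAc)4 (divalent rhodium), should give methyl 2-(dimethoxyphosphoryl)-2-[2,6-dimethoxy-3-(prop-2-yn-1-yloxy)phenoxy]acetate F1. Horner–Wadsworth–Emmons olefination of **7** with F1 (NaH, THF), with lactonisation of the olefination product on warming, rejoins the route at **15**.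

**Step 10.** Over-oxidation of the electron-rich C3'=C4' double bond or of ring C, acid-promoted loss of the MOM group, or incomplete conversion on the chromium residues may erode the material. Fallback: starting from **19**, hydride abstraction with DDQ in wet CH2Cl2 and capture of the cation by water should give the lactol 3-[(2-hydroxy-6,8-dimethoxy-2H-chromen-7-yl)oxy]-6,8-dimethoxy-7-(methoxymethoxy)-2H-chromen-2-one F2. Oxidation of F2 with MnO2 rejoins the route at **20**.

**Step 2.** Metalation may be incomplete or may attack the MOM acetal, and the electron-rich phenol may be over-oxidised by peroxide. Fallback: starting from **2**, electrophilic bromination with NBS in MeCN (ortho to one methoxy group and para to the other) should give 1-bromo-2,4-dimethoxy-3-(methoxymethoxy)benzene F3. Bromine–lithium exchange of F3 with n-BuLi at −78 °C then fixes the site of the metal and rejoins the route at aryllithium **3**.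

## Further compounds

F0 | step 9 | none | none
F1 | step 8 | methyl 2-(dimethoxyphosphoryl)-2-[2,6-dimethoxy-3-(prop-2-yn-1-yloxy)phenoxy]acetate (racemic) | C#CCOc1ccc(OC)c(OC(C(=O)OC)P(=O)(OC)OC)c1OC
F2 | step 10 | 3-[(2-hydroxy-6,8-dimethoxy-2H-chromen-7-yl)oxy]-6,8-dimethoxy-7-(methoxymethoxy)-2H-chromen-2-one (racemic lactol) | COCOc1c(OC)cc2cc(Oc3c(OC)cc4C=CC(O)Oc4c3OC)c(=O)oc2c1OC
F3 | step 2 | 1-bromo-2,4-dimethoxy-3-(methoxymethoxy)benzene | COCOc1c(OC)ccc(Br)c1OC
A1 | alternative 1 | 3-[(6,8-dimethoxy-2-oxo-2H-chromen-7-yl)oxy]-7-hydroxy-6,8-dimethoxy-3,4-dihydro-2H-chromen-2-one (racemic) | COc1cc2CC(Oc3c(OC)cc4ccc(=O)oc4c3OC)C(=O)Oc2c(OC)c1O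
A2 | alternative 1 | 1,3-dimethoxyacetone | COCC(=O)COC
A3 | alternative 1 | dimethyl 2-[(6,8-dimethoxy-2-oxo-2H-chromen-7-yl)oxy]-4-(methoxymethylidene)pentanedioate (racemic, alkene geometry immaterial) | COC=C(CC(Oc1c(OC)cc2ccc(=O)oc2c1OC)C(=O)OC)C(=O)OC
A4 | alternative 2 | 2-[(6,8-dimethoxy-2-oxo-2H-chromen-7-yl)oxy]-3-[3,5-dimethoxy-2,4-bis(methoxymethoxy)phenyl]propanoic acid (racemic) | OC(=O)C(Cc1cc(OC)c(OCOC)c(OC)c1OCOC)Oc1c(OC)cc2ccc(=O)oc2c1OC
A5 | alternative 2 | isofraxidin (7-hydroxy-6,8-dimethoxy-2H-chromen-2-one) | COc1cc2ccc(=O)oc2c(OC)c1O
A6 | alternative 2 | 2-[3,5-dimethoxy-2,4-bis(methoxymethoxy)phenyl]acetaldehyde | O=CCc1cc(OC)c(OCOC)c(OC)c1OCOC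
A7 | alternative 2 | chloroform | ClC(Cl)Cl
A8 | alternative 3 | methyl 4-(benzyloxy)-2-[(tert-butyldimethylsilyl)oxy]-5-hydroxy-3-methoxybenzoate | COC(=O)c1cc(O)c(OCc2ccccc2)c(OC)c1O[Si](C)(C)C(C)(C)C
A9 | alternative 3 | {[4-(benzyloxy)-3-methoxyfuran-2-yl]oxy}(tert-butyl)dimethylsilane | CC(C)(C)[Si](C)(C)Oc1occ(OCc2ccccc2)c1OC
A10 | alternative 3 | methyl propiolate | C#CC(=O)OC
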